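**Plan**

1. Retrosynthesis cuts (a) the seven O–CH3 bonds of a heptamethyl ether; (b) the two aryl–C(=O) bonds to the 2,6-dioxygenated rings, back to a bis(Weinreb amide); (c) the biaryl bond C-5 (ring A)–C-6 (ring B), each catechol ring numbered with the chain carbon as C-1 and the oxygens on C-3 and C-4; (d) the C-7–C-8 bond of each chain (alkene cross-metathesis).
2. Forward: oct-7-enoic acid becomes a Weinreb amide; cross-metathesis with eugenol and hydrogenation give the ring A half (free OH on C-4, OMe on C-3); O-methylation of part of it gives the ring B half; oxidative phenol–arene coupling joins them; both acylresorcinol rings are attached in one operation; all methyl ethers are cleaved last.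
3. Enabling feature: in ring A the C-4 phenol oxygen activates C-3, C-5 and C-1, of which C-3 bears OMe and C-1 the chain, so only C-5–H can couple; in ring B, C-6–H is para to the C-3 methoxy oxygen and ortho to the chain, the most nucleophilic CH of a 4-alkylveratrole. One free phenol against a fully methylated partner assigns the roles of radical precursor and nucleophile.
4. The acylresorcinol rings are withheld until after the coupling because their C-3 positions would compete as nucleophiles; the Weinreb amides stand in for them.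
5. Stereochemistry: the target has no stereocentre, and its biaryl axis, flanked only by OH and CH2, is not configurationally stable; the alkene geometry from metathesis is erased by hydrogenation.

Key step: step 5

Remark: oct-7-enoic acid, eugenol and 1,3-dimethoxybenzene are taken as commercial; step 4 is run on about three quarters of 6, so that 7 is at hand in threefold excess for step 5.

**Route**

Step 1
Reactants: 1 oct-7-enoic acid
Product: 3 N-methoxy-N-methyloct-7-enamide, via acyl imidazole 2 (not isolated)
Conditions: 1,1'-carbonyldiimidazole (1.1 equiv), CH2Cl2, rt, 1 h; then MeNH(OMe)·HCl (1.2 equiv), rt, 12 h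
Reagents that add atoms: N,O-dimethylhydroxylamine hydrochloride, CNOC.Cl; 1,1'-carbonyldiimidazole, O=C(n1ccnc1)n1ccnc1 (its imidazolyl group stays only in 2)
Why: Carbonyldiimidazole activation gives acyl imidazole 2, which acylates the amine freed from its salt (Weinreb amide formation); the terminal alkene is inert.

Step 2
Reactants: 3 N-methoxy-N-methyloct-7-enamide; 4 eugenol (4-allyl-2-methoxyphenol, 3 equiv)
Product: 5 (E)-9-(4-hydroxy-3-methoxyphenyl)-N-methoxy-N-methylnon-7-enamide
Conditions: second-generation Grubbs catalyst RuCl2(=CHPh)(H2IMes)(PCy3) (3 mol %), 1,4-benzoquinone (10 mol %), CH2Cl2, 40 °C, argon sparge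
Reagents that add atoms: none
Why: Olefin cross-metathesis of two unhindered terminal alkenes, driven by excess 4 and loss of ethene; 1,4-benzoquinone should suppress ruthenium hydride isomerisation of the allylarene, and the E/Z mixture expected (mainly E) converges in step 3.

Step 3
Reactants: 5 (E)-9-(4-hydroxy-3-methoxyphenyl)-N-methoxy-N-methylnon-7-enamide
Product: 6 9-(4-hydroxy-3-methoxyphenyl)-N-methoxy-N-methylnonanamide
Conditions: H2 (1 atm), 10% Pd/C, EtOAc, rt
Reagents that add atoms: none
Why: Heterogeneous hydrogenation should saturate the disubstituted alkene of both geometric isomers while the arene, the phenol and the N–O bond of the Weinreb amide are left alone at one atmosphere.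

Step 4
Reactants: 6 9-(4-hydroxy-3-methoxyphenyl)-N-methoxy-N-methylnonanamide
Product: 7 9-(3,4-dimethoxyphenyl)-N-methoxy-N-methylnonanamide
Conditions: MeI (1.5 equiv), K2CO3 (2 equiv), acetone, reflux
Reagents that add atoms: iodomethane, CI
Why: Williamson ether synthesis on the potassium phenoxide; the Weinreb amide has no site that is alkylated under these conditions.

Step 5
Reactants: 6 9-(4-hydroxy-3-methoxyphenyl)-N-methoxy-N-methylnonanamide (1 equiv); 7 9-(3,4-dimethoxyphenyl)-N-methoxy-N-methylnonanamide (3 equiv)
Product: 8 9-{2-[2-hydroxy-3-methoxy-5-(9-(methoxy(methyl)amino)-9-oxononyl)phenyl]-4,5-dimethoxyphenyl}-N-methoxy-N-methylnonanamide (ring A C-5 joined to ring B C-6)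
Conditions: FeCl3 (10 mol %), t-BuOOt-Bu (1.5 equiv), (CF3)2CHOH (HFIP), rt; excess 7 recovered by chromatography
Reagents that add atoms: none
Why: FeCl3 binds phenol 6 as a trivalent iron phenolate, which the peroxide oxidises to an iron-bound phenoxyl radical with spin density on the ring carbons ortho and para to oxygen; the electron-rich arene 7 adds to it through its most nucleophilic CH, and a second one-electron oxidation with loss of two protons restores both aromatic rings. The closest known reaction type is the iron-catalysed oxidative cross-dehydrogenative coupling of phenols with alkoxyarenes in HFIP, whose metal-free counterpart is the anodic phenol–arene cross-coupling. No ring is closed and no stereocentre is formed. Site selectivity on ring A is fixed because, of the three positions ortho and para to the C-4 oxygen, C-3 carries the methoxy group and C-1 the chain, so only C-5 can lose a proton and rearomatise; on ring B, C-6 is para to the C-3 methoxy oxygen and ortho to the chain, whereas C-5 is only ortho-activated and C-2 is flanked on both sides. Cross- over homo-coupling rests on the division of roles: only 6 has a free OH and is oxidised at low potential, 7 is the neutral nucleophile in threefold excess, HFIP hydrogen-bonds to unoxidised 6 and lowers its nucleophilicity, and the product phenol has no free ortho or para CH left for a second coupling. The acylresorcinol rings are absent at this stage on purpose, since their C-3 positions would compete with C-6 of ring B as nucleophiles.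

Step 6
Reactants: 8 biaryl bis(Weinreb amide); 9 1,3-dimethoxybenzene (6 equiv)
Product: 12 1-(2,6-dimethoxyphenyl)-9-{2-[5-(9-(2,6-dimethoxyphenyl)-9-oxononyl)-2-hydroxy-3-methoxyphenyl]-4,5-dimethoxyphenyl}nonan-1-one, via 2,6-dimethoxyphenyllithium 10 (not isolated), via trilithium tetrahedral adduct 11 (not isolated)
Conditions: 9, n-BuLi (5.5 equiv), THF, 0 °C to rt, 2 h; then 8, −78 °C to 0 °C; 1 M aq HCl
Reagents that add atoms: n-butyllithium, [Li]CCCC (its lithium stays only in 10 and 11)
Why: Directed ortho-lithiation of 9 between its two methoxy groups gives 10, which should add once to each Weinreb amide because the chelated adduct 11 holds until the acidic quench (Weinreb ketone synthesis); the first equivalent of 10 is spent on the phenol of 8, whose lithium phenoxide is inert.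

Step 7
Reactants: 12 heptamethyl ether diketone
Product: 13 1-(2,6-dihydroxyphenyl)-9-{2-[5-(9-(2,6-dihydroxyphenyl)-9-oxononyl)-2,3-dihydroxyphenyl]-4,5-dihydroxyphenyl}nonan-1-one (target)
Conditions: BBr3 (14 equiv), CH2Cl2, −78 °C to rt, 12 h; then degassed MeOH/H2O, 0 °C, under argon
Reagents that add atoms: none
Why: Lewis acid demethylation of aryl methyl ethers by boron coordination at oxygen and bromide attack at methyl; the ethers ortho to each ketone are helped by chelation, the ketones and saturated chains are inert, and only one hydroxyl is ortho to the biaryl bond, so no dibenzofuran can close.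

**Compound list**

1 | oct-7-enoic acid | C=CCCCCCC(=O)O | starting material
2 | 1-(imidazol-1-yl)oct-7-en-1-one (acyl imidazole, not isolated) | C=CCCCCCC(=O)n1ccnc1 | intermediate
3 | N-methoxy-N-methyloct-7-enamide | C=CCCCCCC(=O)N(C)OC | intermediate
4 | eugenol (4-allyl-2-methoxyphenol) | C=CCc1ccc(O)c(OC)c1 | starting material
5 | (E)-9-(4-hydroxy-3-methoxyphenyl)-N-methoxy-N-methylnon-7-enamide (E isomer shown; the Z isomer may accompany it) | CON(C)C(=O)CCCCC/C=C/Cc1ccc(O)c(OC)c1 | intermediate
6 | 9-(4-hydroxy-3-methoxyphenyl)-N-methoxy-N-methylnonanamide | CON(C)C(=O)CCCCCCCCc1ccc(O)c(OC)c1 | intermediate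
7 | 9-(3,4-dimethoxyphenyl)-N-methoxy-N-methylnonanamide | CON(C)C(=O)CCCCCCCCc1ccc(OC)c(OC)c1 | intermediate
8 | 9-{2-[2-hydroxy-3-methoxy-5-(9-(methoxy(methyl)amino)-9-oxononyl)phenyl]-4,5-dimethoxyphenyl}-N-methoxy-N-methylnonanamide | CON(C)C(=O)CCCCCCCCc1cc(OC)c(O)c(-c2cc(OC)c(OC)cc2CCCCCCCCC(=O)N(C)OC)c1 | intermediate
9 | 1,3-dimethoxybenzene | COc1cccc(OC)c1 | starting material
10 | 2,6-dimethoxyphenyllithium (not isolated) | [Li]c1c(OC)cccc1OC | intermediate
11 | trilithium salt of the double tetrahedral adduct of 10 to 8 (not isolated; the two new carbinol centres are unassigned and vanish on quench) | [Li]OC(CCCCCCCCc1cc(OC)c(O[Li])c(-c2cc(OC)c(OC)cc2CCCCCCCCC(O[Li])(N(C)OC)c2c(OC)cccc2OC)c1)(N(C)OC)c1c(OC)cccc1OC | intermediate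
12 | 1-(2,6-dimethoxyphenyl)-9-{2-[5-(9-(2,6-dimethoxyphenyl)-9-oxononyl)-2-hydroxy-3-methoxyphenyl]-4,5-dimethoxyphenyl}nonan-1-one | COc1cccc(OC)c1C(=O)CCCCCCCCc1cc(OC)c(O)c(-c2cc(OC)c(OC)cc2CCCCCCCCC(=O)c2c(OC)cccc2OC)c1 | intermediate
13 | 1-(2,6-dihydroxyphenyl)-9-{2-[5-(9-(2,6-dihydroxyphenyl)-9-oxononyl)-2,3-dihydroxyphenyl]-4,5-dihydroxyphenyl}nonan-1-one | O=C(CCCCCCCCc1cc(O)c(O)c(-c2cc(O)c(O)cc2CCCCCCCCC(=O)c2c(O)cccc2O)c1)c1c(O)cccc1O | target

**Step count and risks**

Total steps: 7. Longest linear sequence: 7 (steps 1 to 7; the ring B half 7 branches from 6 through step 4).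

Steps most likely to fail:

1. Step 5. The oxidised phenol may be intercepted by a second molecule of 6 in place of 7 (homo-coupling), C–O bond formation may compete with C–C bond formation, and hydrogen abstraction at the benzylic CH2 groups may consume material. The fallback sets out from 7 and 6 and comes back at 8. Compound 7 is brominated with NBS in MeCN para to the C-3 methoxy group to give 9-(2-bromo-4,5-dimethoxyphenyl)-N-methoxy-N-methylnonanamide F1. Miyaura borylation (B2pin2, Pd(dppf)Cl2, KOAc, dioxane, 90 °C) should turn it into the pinacol boronate 9-[4,5-dimethoxy-2-(4,4,5,5-tetramethyl-1,3,2-dioxaborolan-2-yl)phenyl]-N-methoxy-N-methylnonanamide F2. Compound 6 is brominated ortho to the phenol (NBS, cat. i-Pr2NH, CH2Cl2, 0 °C) to give 9-(3-bromo-4-hydroxy-5-methoxyphenyl)-N-methoxy-N-methylnonanamide F3. Suzuki–Miyaura coupling of F2 with F3 (Pd(OAc)2, SPhos, K3PO4, toluene/water, 90 °C) should then give 8.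

2. Step 6. The hindered aryllithium may deprotonate alpha to the Weinreb amides, and the addition may stall after the first amide on the aggregated lithium phenoxide. The fallback sets out from 8 and comes back at 13. The phenol of 8 is methylated (MeI, K2CO3, acetone) to give the tetramethoxy biaryl bis(Weinreb amide) F4. LiAlH4 in THF at −78 to 0 °C should reduce both amides to the dialdehyde F5. Addition of 10 (THF, −78 °C) to these more electrophilic carbonyls should give the bis(benzylic alcohol) F6 as a mixture of diastereomers. Dess–Martin periodinane in CH2Cl2 should oxidise it to the octamethyl ether diketone F7, and BBr3 under the conditions of step 7 then gives 13.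

3. Step 7. Ether cleavage may stop short and leave partly methylated mixtures, above all at the second ether of each acylresorcinol ring, and the liberated catechols may oxidise in air during the long exposure. The fallback sets out from 8 and comes back at 13. Compound 8 is treated with 2,6-bis(methoxymethoxy)phenyllithium F9, made from commercial 1,3-bis(methoxymethoxy)benzene F8 and n-BuLi in THF at 0 °C, to give the diketone F10 with four methoxymethyl ethers on the resorcinol rings. HCl in MeOH at rt should remove the four acetals and give the tri-O-methyl ether F11, so that BBr3 in CH2Cl2 has only the three catechol methyl ethers left to cleave on the way to 13.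

**Further compounds**

F1 | step 5 | 9-(2-bromo-4,5-dimethoxyphenyl)-N-methoxy-N-methylnonanamide | CON(C)C(=O)CCCCCCCCc1cc(OC)c(OC)cc1Br
F2 | step 5 | 9-[4,5-dimethoxy-2-(4,4,5,5-tetramethyl-1,3,2-dioxaborolan-2-yl)phenyl]-N-methoxy-N-methylnonanamide | CON(C)C(=O)CCCCCCCCc1cc(OC)c(OC)cc1B1OC(C)(C)C(C)(C)O1
F3 | step 5 | 9-(3-bromo-4-hydroxy-5-methoxyphenyl)-N-methoxy-N-methylnonanamide | CON(C)C(=O)CCCCCCCCc1cc(Br)c(O)c(OC)c1
F4 | step 6 | 9-{2-[2,3-dimethoxy-5-(9-(methoxy(methyl)amino)-9-oxononyl)phenyl]-4,5-dimethoxyphenyl}-N-methoxy-N-methylnonanamide | CON(C)C(=O)CCCCCCCCc1cc(OC)c(OC)c(-c2cc(OC)c(OC)cc2CCCCCCCCC(=O)N(C)OC)c1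
F5 | step 6 | 9-{2-[2,3-dimethoxy-5-(9-oxononyl)phenyl]-4,5-dimethoxyphenyl}nonanal | O=CCCCCCCCCc1cc(OC)c(OC)c(-c2cc(OC)c(OC)cc2CCCCCCCCC=O)c1
F6 | step 6 | 1-(2,6-dimethoxyphenyl)-9-{2-[5-(9-(2,6-dimethoxyphenyl)-9-hydroxynonyl)-2,3-dimethoxyphenyl]-4,5-dimethoxyphenyl}nonan-1-ol (mixture of diastereomers) | COc1cccc(OC)c1C(O)CCCCCCCCc1cc(OC)c(OC)c(-c2cc(OC)c(OC)cc2CCCCCCCCC(O)c2c(OC)cccc2OC)c1
F7 | step 6 | 1-(2,6-dimethoxyphenyl)-9-{2-[5-(9-(2,6-dimethoxyphenyl)-9-oxononyl)-2,3-dimethoxyphenyl]-4,5-dimethoxyphenyl}nonan-1-one | COc1cccc(OC)c1C(=O)CCCCCCCCc1cc(OC)c(OC)c(-c2cc(OC)c(OC)cc2CCCCCCCCC(=O)c2c(OC)cccc2OC)c1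
F8 | step 7 | 1,3-bis(methoxymethoxy)benzene | COCOc1cccc(OCOC)c1
F9 | step 7 | 2,6-bis(methoxymethoxy)phenyllithium | [Li]c1c(OCOC)cccc1OCOC
F10 | step 7 | 1-[2,6-bis(methoxymethoxy)phenyl]-9-{2-[5-(9-(2,6-bis(methoxymethoxy)phenyl)-9-oxononyl)-2-hydroxy-3-methoxyphenyl]-4,5-dimethoxyphenyl}nonan-1-one | COCOc1cccc(OCOC)c1C(=O)CCCCCCCCc1cc(OC)c(O)c(-c2cc(OC)c(OC)cc2CCCCCCCCC(=O)c2c(OCOC)cccc2OCOC)c1
F11 | step 7 | 1-(2,6-dihydroxyphenyl)-9-{2-[5-(9-(2,6-dihydroxyphenyl)-9-oxononyl)-2-hydroxy-3-methoxyphenyl]-4,5-dimethoxyphenyl}nonan-1-one | O=C(CCCCCCCCc1cc(OC)c(O)c(-c2cc(OC)c(OC)cc2CCCCCCCCC(=O)c2c(O)cccc2O)c1)c1c(O)cccc1O
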